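Ring A is a di-ortho-substituted benzoyl unit: C1 carries the ester carbonyl and is crowded by the heptyl chain on C2 and the methoxy group on C6. The C(=O)–O bond to O4 of ring B is therefore formed first, with linear dec-2-ynoic acid, and ring A is then built around the triple bond. In one operation the ynoate carbons (future C1 and C2) take up a 1,1-dimethoxy-3-silyloxybutadiene (future C3–C6) in a [4+2] cycloaddition that forms C2–C3 and C1–C6, aromatizes, and sets the 4-OH/6-OMe pattern. The precursor is benzyl 4-(dec-2-ynoyloxy)-2-methoxy-6-pentylbenzoate, with ring B complete and its acid held as a benzyl ester.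

Key step: step 9

Assumption: 14 and 15 are not isolated; aromatization is taken to occur during heating and the Si–O bond to be cleaved in the acidic work-up, so 16 is the first isolated product of step 9.

Step 1
Reactants: 1 olivetolic acid (2,4-dihydroxy-6-pentylbenzoic acid)
Product: 2 benzyl 2,4-dihydroxy-6-pentylbenzoate
Conditions: BnBr (1.05 equiv), KHCO3 (1.2 equiv), DMF, rt
Reagents that add atoms: benzyl bromide, BrCc1ccccc1
Why: Bicarbonate deprotonates only the carboxylic acid, so SN2 O-alkylation of the carboxylate should give the benzyl ester with both phenols left free, and the mild temperature avoids decarboxylation of the beta-resorcylic acid.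

Step 2
Reactants: 2 benzyl 2,4-dihydroxy-6-pentylbenzoate
Product: 3 benzyl 2-hydroxy-6-pentyl-4-(prop-2-en-1-yloxy)benzoate
Conditions: allyl bromide (1.1 equiv), K2CO3 (1.2 equiv), acetone, rt to 40 °C
Reagents that add atoms: allyl bromide, C=CCBr
Why: Williamson ether synthesis in which the 2-OH is held in a hydrogen bond to the ester carbonyl and shielded by it, so one equivalent of allyl bromide with a weak base should alkylate the free, more acidic 4-OH selectively.

Step 3
Reactants: 3 benzyl 2-hydroxy-6-pentyl-4-(prop-2-en-1-yloxy)benzoate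
Product: 4 benzyl 2-methoxy-6-pentyl-4-(prop-2-en-1-yloxy)benzoate
Conditions: MeI (3 equiv), K2CO3 (2 equiv), DMF, 50 °C
Reagents that add atoms: iodomethane, CI
Why: Williamson methylation of the chelated salicylate-type phenol, the only acidic site left, under slightly more forcing conditions that the benzyl ester and the allyl ether tolerate.

Step 4
Reactants: 4 benzyl 2-methoxy-6-pentyl-4-(prop-2-en-1-yloxy)benzoate
Product: 5 benzyl 4-hydroxy-2-methoxy-6-pentylbenzoate
Conditions: Pd(PPh3)4 (3 mol%), morpholine (5 equiv), THF, rt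
Reagents that add atoms: none
Why: Tsuji-Trost-type deallylation in which zerovalent palladium ionizes the aryl allyl ether to a pi-allyl complex that morpholine captures, freeing the 4-OH without touching the benzyl ester or the methyl ether.

Step 5
Reactants: 5 benzyl 4-hydroxy-2-methoxy-6-pentylbenzoate; 6 dec-2-ynoic acid
Product: 7 benzyl 4-(dec-2-ynoyloxy)-2-methoxy-6-pentylbenzoate
Conditions: DCC (1.2 equiv), DMAP (0.1 equiv), CH2Cl2, 0 °C to rt
Reagents that add atoms: none
Why: Steglich esterification in which DCC activates the unhindered ynoic acid as its O-acylisourea and catalytic DMAP passes the linear acyl group to the single free phenol, the low temperature limiting conjugate addition to the triple bond.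

Step 6
Reactants: 8 acetyl chloride; 9 1,1-dichloroethene
Product: 11 4,4-dichlorobut-3-en-2-one, via 4,4,4-trichlorobutan-2-one 10 (not isolated)
Conditions: AlCl3 (1.1 equiv), CH2Cl2, 0 °C to rt; ice/aq HCl quench; steam distillation
Reagents that add atoms: none
Why: Friedel-Crafts-type acylation of an alkene (Darzens-Nenitzescu reaction) in which the acylium ion adds to the CH2 terminus of 1,1-dichloroethene, chloride capture gives 10, and beta-elimination of HCl on steam distillation should give the conjugated dichlorovinyl ketone.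

Step 7
Reactants: 11 4,4-dichlorobut-3-en-2-one
Product: 12 4,4-dimethoxybut-3-en-2-one
Conditions: NaOMe (2.2 equiv), MeOH, 0 °C to rt
Reagents that add atoms: sodium methoxide, [Na+].[O-]C
Why: Two successive addition-elimination reactions (nucleophilic vinylic substitution) of methoxide at the beta carbon of this vinylogous acid chloride should replace both chlorides and give the acyl ketene acetal.

Step 8
Reactants: 12 4,4-dimethoxybut-3-en-2-one
Product: 13 1,1-dimethoxy-3-(trimethylsilyloxy)buta-1,3-diene
Conditions: TMSCl (1.5 equiv), Et3N (2 equiv), ZnCl2 (3 mol%), toluene, 40 °C; filtration under N2; distillation under reduced pressure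
Reagents that add atoms: chlorotrimethylsilane, C[Si](C)(C)Cl
Why: Soft enolization and O-silylation of the methyl ketone (silyl enol ether formation), the standard entry to 2-silyloxybuta-1,3-dienes from enones, should give the diene because the methyl group is the only enolizable position.

Step 9
Reactants: 7 benzyl 4-(dec-2-ynoyloxy)-2-methoxy-6-pentylbenzoate; 13 1,1-dimethoxy-3-(trimethylsilyloxy)buta-1,3-diene
Product: 16 benzyl 4-[(2-heptyl-4-hydroxy-6-methoxybenzoyl)oxy]-2-methoxy-6-pentylbenzoate, via cyclohexadiene ketal cycloadduct 14 (not isolated), via aryl trimethylsilyl ether 15 (not isolated)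
Conditions: 13 (4 equiv, in two portions), toluene (2 M), sealed tube, 120 °C, 24–48 h; then 1 M aq HCl, THF, rt
Reagents that add atoms: none
Why: The electron-rich diene 13 and the electron-poor triple bond of 7 should combine in a polarized, asynchronous normal-demand Diels-Alder reaction in which the CH2 terminus of 13 bonds to the heptyl-bearing beta carbon of the ynoate and the C(OMe)2 carbon bonds to the alpha carbon. Ring A thus closes by an intermolecular [4+2] cycloaddition that forms C2–C3 and C1–C6 together and gives the 1,4-cyclohexadiene ketal 14, which aromatizes by 1,4-elimination of methanol to the aryl silyl ether 15, and the acidic work-up cleaves the Si–O bond to give phenol 16. The closest known reaction type is the Diels-Alder/aromatization of 1,1-dialkoxy-3-silyloxybuta-1,3-dienes with alkyl alk-2-ynoates to give 2-alkyl-4-hydroxy-6-alkoxybenzoates. No stereocenter is created, because the only sp3 ring carbons of 14 become aromatic. The step needs regioselectivity, which the matched polarization secures: the largest HOMO coefficient of 13 lies on its unsubstituted CH2 terminus and the largest LUMO coefficient of 7 on the beta carbon, so methoxy ends up at C6 next to the ester and hydroxyl at C4. The aryloxy group of ring B, a weaker donor than an alkoxy group because of its para benzyl ester, lowers the ynoate LUMO, and the excess diene should scavenge the liberated methanol before it can attack the activated aryl ester.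

Step 10
Reactants: 16 benzyl 4-[(2-heptyl-4-hydroxy-6-methoxybenzoyl)oxy]-2-methoxy-6-pentylbenzoate
Product: 17 benzyl 4-[(2-heptyl-4,6-dimethoxybenzoyl)oxy]-2-methoxy-6-pentylbenzoate
Conditions: MeI (3 equiv), K2CO3 (1.5 equiv), acetone, 40 °C
Reagents that add atoms: iodomethane, CI
Why: Williamson methylation of the only acidic group, the unhindered ring A 4-OH, under mild carbonate conditions that should not attack the di-ortho-substituted depside ester or the benzyl ester.

Step 11
Reactants: 17 benzyl 4-[(2-heptyl-4,6-dimethoxybenzoyl)oxy]-2-methoxy-6-pentylbenzoate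
Product: 18 4-[(2-heptyl-4,6-dimethoxybenzoyl)oxy]-2-methoxy-6-pentylbenzoic acid (CNP0274910.0)
Conditions: H2 (1 atm), Pd/C (10 wt% Pd), EtOAc, rt
Reagents that add atoms: none
Why: Catalytic hydrogenolysis of the benzylic C–O bond should free the ring B carboxylic acid under neutral conditions that leave the aryl ester and the methyl ethers untouched.

Compound list
1 | olivetolic acid (2,4-dihydroxy-6-pentylbenzoic acid) | CCCCCc1cc(O)cc(O)c1C(=O)O | starting material
2 | benzyl 2,4-dihydroxy-6-pentylbenzoate | CCCCCc1cc(O)cc(O)c1C(=O)OCc1ccccc1 | intermediate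
3 | benzyl 2-hydroxy-6-pentyl-4-(prop-2-en-1-yloxy)benzoate | CCCCCc1cc(OCC=C)cc(O)c1C(=O)OCc1ccccc1 | intermediate
4 | benzyl 2-methoxy-6-pentyl-4-(prop-2-en-1-yloxy)benzoate | CCCCCc1cc(OCC=C)cc(OC)c1C(=O)OCc1ccccc1 | intermediate
5 | benzyl 4-hydroxy-2-methoxy-6-pentylbenzoate | CCCCCc1cc(O)cc(OC)c1C(=O)OCc1ccccc1 | intermediate
6 | dec-2-ynoic acid | CCCCCCCC#CC(=O)O | starting material
7 | benzyl 4-(dec-2-ynoyloxy)-2-methoxy-6-pentylbenzoate | CCCCCCCC#CC(=O)Oc1cc(CCCCC)c(C(=O)OCc2ccccc2)c(OC)c1 | intermediate
8 | acetyl chloride | CC(=O)Cl | starting material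
9 | 1,1-dichloroethene | C=C(Cl)Cl | starting material
10 | 4,4,4-trichlorobutan-2-one | CC(=O)CC(Cl)(Cl)Cl | intermediate
11 | 4,4-dichlorobut-3-en-2-one | CC(=O)C=C(Cl)Cl | intermediate
12 | 4,4-dimethoxybut-3-en-2-one | CC(=O)C=C(OC)OC | intermediate
13 | 1,1-dimethoxy-3-(trimethylsilyloxy)buta-1,3-diene | C=C(O[Si](C)(C)C)C=C(OC)OC | intermediate
14 | benzyl 4-{[2-heptyl-6,6-dimethoxy-4-(trimethylsilyloxy)cyclohexa-1,4-diene-1-carbonyl]oxy}-2-methoxy-6-pentylbenzoate | CCCCCCCC1=C(C(=O)Oc2cc(CCCCC)c(C(=O)OCc3ccccc3)c(OC)c2)C(OC)(OC)C=C(O[Si](C)(C)C)C1 | intermediate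
15 | benzyl 4-{[2-heptyl-6-methoxy-4-(trimethylsilyloxy)benzoyl]oxy}-2-methoxy-6-pentylbenzoate | CCCCCCCc1cc(O[Si](C)(C)C)cc(OC)c1C(=O)Oc1cc(CCCCC)c(C(=O)OCc2ccccc2)c(OC)c1 | intermediate
16 | benzyl 4-[(2-heptyl-4-hydroxy-6-methoxybenzoyl)oxy]-2-methoxy-6-pentylbenzoate | CCCCCCCc1cc(O)cc(OC)c1C(=O)Oc1cc(CCCCC)c(C(=O)OCc2ccccc2)c(OC)c1 | intermediate
17 | benzyl 4-[(2-heptyl-4,6-dimethoxybenzoyl)oxy]-2-methoxy-6-pentylbenzoate | CCCCCCCc1cc(OC)cc(OC)c1C(=O)Oc1cc(CCCCC)c(C(=O)OCc2ccccc2)c(OC)c1 | intermediate
18 | 4-[(2-heptyl-4,6-dimethoxybenzoyl)oxy]-2-methoxy-6-pentylbenzoic acid | CCCCCCCc1cc(OC)cc(OC)c1C(=O)Oc1cc(CCCCC)c(C(=O)O)c(OC)c1 | target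

Total step count: 11. Longest linear sequence: 8 steps (steps 1, 2, 3, 4, 5, 9, 10, 11, from olivetolic acid); the diene branch (steps 6, 7, 8) joins at step 9.

Steps most likely to fail

Step 9. The cycloaddition at the heptyl-shielded beta carbon is slow, so during the long heating the nucleophilic diene or the liberated methanol may instead attack the activated aryl ester carbonyl, transferring the acyl group and releasing the ring B phenol, or the diene may decompose first. The fallback sets out from 6 (using 13 and 5 as well) and comes back at 17. Ring A is built on an alkyl ynoate, the precedented dienophile class, and the hindered ester is then made by the classical mixed-anhydride depside coupling. Acid 6 is alkylated with BnBr and K2CO3 in DMF to benzyl dec-2-ynoate F1. Heating F1 with 13 should give, through the cycloadduct benzyl 2-heptyl-6,6-dimethoxy-4-(trimethylsilyloxy)cyclohexa-1,4-diene-1-carboxylate F2 and the aryl silyl ether benzyl 2-heptyl-6-methoxy-4-(trimethylsilyloxy)benzoate F3, after acidic work-up benzyl 2-heptyl-4-hydroxy-6-methoxybenzoate F4. Methylation with MeI and K2CO3 gives benzyl 2-heptyl-4,6-dimethoxybenzoate F5, and hydrogenolysis over Pd/C gives 2-heptyl-4,6-dimethoxybenzoic acid F6. Trifluoroacetic anhydride in toluene at rt converts F6 into 2-heptyl-4,6-dimethoxybenzoic trifluoroacetic anhydride F7, whose acylium-like carbonyl should acylate phenol 5 despite the two ortho groups and give 17.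

Step 5. The O-acylisourea may rearrange to the unreactive N-acylurea, or DMAP may add to the activated triple bond, before the electron-poor phenol is acylated. The fallback sets out from 6 and comes back at 7. Acid 6 is converted with oxalyl chloride and catalytic DMF in CH2Cl2 into the isolated dec-2-ynoyl chloride F8, which acylates phenol 5 in CH2Cl2 at −20 °C with 2,6-lutidine as a non-nucleophilic base, so that no carbodiimide and no nucleophilic catalyst are present.

Step 8. The trimethylsilyl enol ether and ketene acetal may hydrolyse during filtration and distillation, or enolization may be incomplete, so the diene is lost or impure. The fallback sets out from 12 and comes back at 16. Ketone 12 is silylated with TBSOTf and Et3N in Et2O at 0 °C to the more robust 3-(tert-butyldimethylsilyloxy)-1,1-dimethoxybuta-1,3-diene F9, which is heated with 7 as in step 9. The cycloadduct benzyl 4-{[4-(tert-butyldimethylsilyloxy)-2-heptyl-6,6-dimethoxycyclohexa-1,4-diene-1-carbonyl]oxy}-2-methoxy-6-pentylbenzoate F10 should aromatize to the aryl silyl ether benzyl 4-{[4-(tert-butyldimethylsilyloxy)-2-heptyl-6-methoxybenzoyl]oxy}-2-methoxy-6-pentylbenzoate F11, and cleavage with TBAF buffered with AcOH in THF at 0 °C gives 16.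

Further compounds
F1 | step 9 | benzyl dec-2-ynoate | CCCCCCCC#CC(=O)OCc1ccccc1
F2 | step 9 | benzyl 2-heptyl-6,6-dimethoxy-4-(trimethylsilyloxy)cyclohexa-1,4-diene-1-carboxylate | CCCCCCCC1=C(C(=O)OCc2ccccc2)C(OC)(OC)C=C(O[Si](C)(C)C)C1
F3 | step 9 | benzyl 2-heptyl-6-methoxy-4-(trimethylsilyloxy)benzoate | CCCCCCCc1cc(O[Si](C)(C)C)cc(OC)c1C(=O)OCc1ccccc1
F4 | step 9 | benzyl 2-heptyl-4-hydroxy-6-methoxybenzoate | CCCCCCCc1cc(O)cc(OC)c1C(=O)OCc1ccccc1
F5 | step 9 | benzyl 2-heptyl-4,6-dimethoxybenzoate | CCCCCCCc1cc(OC)cc(OC)c1C(=O)OCc1ccccc1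
F6 | step 9 | 2-heptyl-4,6-dimethoxybenzoic acid | CCCCCCCc1cc(OC)cc(OC)c1C(=O)O
F7 | step 9 | 2-heptyl-4,6-dimethoxybenzoic trifluoroacetic anhydride | CCCCCCCc1cc(OC)cc(OC)c1C(=O)OC(=O)C(F)(F)F
F8 | step 5 | dec-2-ynoyl chloride | CCCCCCCC#CC(=O)Cl
F9 | step 8 | 3-(tert-butyldimethylsilyloxy)-1,1-dimethoxybuta-1,3-diene | C=C(O[Si](C)(C)C(C)(C)C)C=C(OC)OC
F10 | step 8 | benzyl 4-{[4-(tert-butyldimethylsilyloxy)-2-heptyl-6,6-dimethoxycyclohexa-1,4-diene-1-carbonyl]oxy}-2-methoxy-6-pentylbenzoate | CCCCCCCC1=C(C(=O)Oc2cc(CCCCC)c(C(=O)OCc3ccccc3)c(OC)c2)C(OC)(OC)C=C(O[Si](C)(C)C(C)(C)C)C1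
F11 | step 8 | benzyl 4-{[4-(tert-butyldimethylsilyloxy)-2-heptyl-6-methoxybenzoyl]oxy}-2-methoxy-6-pentylbenzoate | CCCCCCCc1cc(O[Si](C)(C)C(C)(C)C)cc(OC)c1C(=O)Oc1cc(CCCCC)c(C(=O)OCc2ccccc2)c(OC)c1
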